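## Structural features

Sideroxylonal C is a 2-arylchromane: benzene ring A is fused through C4a and C8a to the dihydropyran ring B (O1, C2, C3, C4), and a second benzene ring, ring C, is attached to C2 through C1'. Both arenes are phloroglucinol units with two formyl groups each, at C6 and C8 in ring A and at C3' and C5' in ring C. Every aromatic carbon is therefore substituted, and each formyl group lies between two oxygen-bearing carbons. Ring B carries three contiguous stereocentres, C2 (aryl), C3 (isopropyl) and C4 (isobutyl), all R, with each neighbouring pair trans. The fragile elements are the four salicylaldehyde-type groups with their free phenols, the benzylic C2–O1 bond, which ionises under acid and can scramble C2, and C3, which can epimerise whenever C2 is at the aldehyde or oxocarbenium level. C4 is benzylic but not acidic and serves as the stereochemical anchor. The real difficulty is the junction between a hexasubstituted arene and a branched stereogenic secondary carbon (C4) flanked by a second stereocentre (C3), together with the need to place two formyl carbons on a ring that has no free position. The key step uses the fact that C4a, lying between the oxygenated carbons C5 and C8a, corresponds to the central carbon of a malonate, while C6 and C8, on either side of the oxygenated C7, correspond to the two methylene carbons of a 3-oxoglutarate whose ester groups are latent formyl groups; ring A can thus be grown onto an acyclic chain in which C3 and C4 are already set.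

## Logic of the disconnections

18 ⇒ 17. The five phenolic O–H groups are traced back to O–CH3 bonds. Free formyl-phloroglucinols would not survive hydride, oxidant and Lewis acid, so the ethers give a robust, non-acidic intermediate. The forward step must cleave five ethers without touching four aldehydes or the C2–O1 bond; every methoxy group is ortho to a formyl group, which helps.

17 ⇒ 16. The C3'–CHO and C5'–CHO bonds are cut. These are the only free arene positions left and each is activated by three methoxy groups, so ring C can enter earlier as a simple symmetric arene. The forward step must formylate twice without ionising C2–O1.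

16 ⇒ 15 ⇒ 14 ⇒ 13. No skeletal bond is cut. The ring A formyl groups are traced through the diol 15 to the ester groups of 14, because ring A has no free position and its formyl carbons must arrive with the ring. The two O–CH3 bonds of 14 are then removed to give 13; the phenols must be capped before reduction, otherwise ortho-hydroxybenzyl alcohols would shed water.

13 ⇒ 10 + 11. The C2–C1' and O1–C2 bonds are cut. C2 is at the acetal level and sits next to a ring A phenol, so it can close ring B and then act as an oxocarbenium electrophile toward 11 (through 12). This removes rings B and C in one operation. The forward step must add the arene trans to the C3 substituent.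

10 ⇒ 6 + 7 (key). The C5–C6 and C8–C8a bonds are cut, which removes ring A altogether and leaves a malonate on C4 and a five-carbon commercially available unit. The forward step must acylate both methylene carbons of 7 at carbon, spare the acetal, and leave C3 and C4 untouched. The half-ester salt 6 is used instead of the diester 5 because a stabilised enolate will not attack a hindered methyl ester and 7 self-condenses under forcing conditions. One carboxyl is therefore activated (8) and the other closes the ring as an ester (9).

6 ⇒ 5. One ester O–CH3 bond is restored. Monohydrolysis under base keeps the acetal intact.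

5 ⇒ 3 + 1. The C3–C4 bond is cut (with the acetal traced to the aldehyde 4). C3 is alpha to an aldehyde and C4 is beta to two esters, which is a Michael retron. Two stereocentres come from achiral partners in one catalytic step. The forward step needs syn diastereoselection, facial control and immediate protection of the aldehyde.

3 ⇒ 1 + 2. The C4=C4a double bond is cut by a condensation retron, leading to two commodity chemicals. The two esters are identical, so no alkene geometry has to be controlled.

## Other disconnections considered

Alternative 1: The cut is C4–C4a plus O1–C2, which leaves benzene-1,3,5-triol A2 and (2E)-5-methyl-2-(propan-2-yl)hex-2-enal A1, the aldol condensation dimer of 1.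
- Forward step: a chiral primary amine salt would turn A1 into an iminium ion, A2 would add through a ring carbon to the beta carbon, the enamine would be protonated at C3, and the adjacent phenol would close on the aldehyde carbon to give lactol A3.
- In favour: the C3/C4 core is reached in about two steps, A2 is symmetric so no regiochemistry arises, and A3 is already the C2 electrophile for ring C.
- Against: the alpha-branched enal A1 forms a hindered iminium ion of poorly defined geometry; C3 is set by protonation, not by C–C bond formation; A2 can be alkylated more than once; and all four formyl groups must then be introduced by electrophilic substitution on an acid-labile 2-arylchromane.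
- Comparison: on step economy this plan is clearly the better one. On the C2 electrophile the two plans are equal, since both pass through a lactol-level chromane. On mechanism the chosen plan relies on the better-understood enamine addition, in which both centres are set in the C–C bond-forming event. On structure the chosen plan brings C6 and C8 in with the ring and so avoids formylating ring A.

Alternative 2: The cut is O1–C2 plus C2–C3, which leaves 2,4-dibromo-6-[(4R)-2,6-dimethylhept-2-en-4-yl]-3,5-dimethoxyphenol A4 and 2-(dimethoxymethyl)-1,3,5-trimethoxybenzene A5.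
- Forward step: Me3SiOTf would exchange the acetal A5 with the phenol of A4 to an aryl oxocarbenium ion, the trisubstituted alkene would attack it through C3, and the tertiary cation would lose a proton to give A6 with a propenyl group on C3.
- In favour: ring C and C2 arrive together, a chair-like closure should set C2 and C3 relative to C4 in one step, and the bromine atoms block C6 and C8 and later serve as handles for formylation.
- Against: A4 must first be made as a single enantiomer, and its C4 is both allylic and benzylic to an electron-rich ring, so it may ionise under the Lewis acid. The phenol, flanked by bromine, is a weak nucleophile. Afterwards the propenyl group must be hydrogenated without loss of the aryl bromides, two bromine–lithium exchanges with formylation are needed, and ring C must still be formylated and the ethers cleaved.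
- Comparison: this plan is the better one in convergence, because C2 and its aryl group are installed with stereocontrol in the ring-forming step and no separate arylation is needed. The chosen plan is safer for the configurational integrity of C4, which never becomes a cation, and needs no alkene reduction or halogen–metal chemistry. Step counts should be about equal once the synthesis of A4 is included.

Alternative 3: The cut is O1–C8a plus C4–C4a, which leaves the aryne precursor 3,5-dimethoxy-2-(trimethylsilyl)phenyl trifluoromethanesulfonate A7 and ethyl (2E,4R,5R)-5-hydroxy-4-(propan-2-yl)-5-(2,4,6-trimethoxyphenyl)pent-2-enoate A8.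
- Forward step: CsF would release the dimethoxy aryne from A7, the alkoxide of A8 would add at the aryne carbon remote from the flanking methoxy group, and the aryl anion would add to the enoate beta carbon to give A9.
- In favour: ring A comes from a simple precursor, C2 and C3 can be set beforehand by reliable aldol methods, C4 is set in an intramolecular conjugate addition, and both arenes keep free positions so all four formyl groups could be introduced in one operation.
- Against: the aryl anion may be protonated before it cyclises, the alkoxide of A8 can undergo retro-aldol cleavage, and the regiochemistry rests only on the inductive bias of one methoxy group. A9 also carries a CH2CO2Et group where isobutyl is required, which costs several repair steps.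
- Comparison: this plan is the better one for formyl introduction (one fourfold formylation, no ester redox) and the equal of the chosen plan in the use of robust chemistry for C2 and C3. The chosen plan has the isobutyl group in place from the first step and should be shorter overall.

Key step: step 4

Remark on the chemistry: 6, 8 and 9 are epimeric mixtures at the former malonate carbon (9 also a keto/enol mixture) and 12 is an anomeric mixture. This is without consequence, because these centres become C4a and the C2 oxocarbenium carbon.

## Route

Step 1
Reactants: 1 3-methylbutanal; 2 dimethyl propanedioate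
Product: 3 dimethyl 2-(3-methylbutylidene)propanedioate
Conditions: nPr2NH (cat.), AcOH (cat.), cyclohexane, reflux, azeotropic removal of H2O
Reagents that add atoms: none
Why: Knoevenagel condensation of an aliphatic aldehyde with a malonate under amine/acid catalysis, a transformation practised on scale for the corresponding diethyl ester; the two esters are identical, so no alkene geometry arises.

Step 2
Reactants: 3 dimethyl 2-(3-methylbutylidene)propanedioate; 1 3-methylbutanal
Product: 5 dimethyl 2-[(4R,5R)-6,6-dimethoxy-2-methyl-5-(propan-2-yl)hexan-4-yl]propanedioate, via Michael aldehyde 4 (not isolated)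
Conditions: (S)-2-[diphenyl(trimethylsilyloxy)methyl]pyrrolidine (20 mol%), PhCO2H (20 mol%), toluene, 0 °C → rt; then HC(OMe)3, MeOH, TsOH·H2O (30 mol%), rt
Reagents that add atoms: trimethyl orthoformate, COC(OC)OC; methanol, CO
Why: Enamine-mediated asymmetric Michael addition to an alkylidene malonate: the (E)-enamine of 1 is shielded on one face by the CPh2OSiMe3 group, so 3 should add to the open Si face through an acyclic synclinal transition state and give the syn adduct with C3 (R) and C4 (R). Acetalisation in the same flask masks the aldehyde before its alpha centre (C3) can epimerise.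

Step 3
Reactants: 5 dimethyl 2-[(4R,5R)-6,6-dimethoxy-2-methyl-5-(propan-2-yl)hexan-4-yl]propanedioate
Product: 6 potassium 2-[(4R,5R)-6,6-dimethoxy-2-methyl-5-(propan-2-yl)hexan-4-yl]-3-methoxy-3-oxopropanoate
Conditions: KOH (1.05 equiv), THF–H2O, 0 °C → rt; evaporate, dry azeotropically with toluene
Reagents that add atoms: potassium hydroxide, [K+].[OH-]
Why: Selective monohydrolysis of a symmetric malonate stops at the half-ester because the carboxylate formed deactivates the second ester. The acetal is stable to base, and the salt is isolated without acidification so that C2 stays masked.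

Step 4
Reactants: 6 potassium 2-[(4R,5R)-6,6-dimethoxy-2-methyl-5-(propan-2-yl)hexan-4-yl]-3-methoxy-3-oxopropanoate; 7 dimethyl 3-oxopentanedioate
Product: 10 dimethyl 5-[(4R,5R)-6,6-dimethoxy-2-methyl-5-(propan-2-yl)hexan-4-yl]-2,4,6-trihydroxybenzene-1,3-dicarboxylate, via acid chloride 8 (not isolated), via acyclic diketo tetraester 9 (not isolated)
Conditions: (COCl)2, DMF (cat.), CH2Cl2, 0 °C; then 7, MgCl2, pyridine, MeCN, 0 °C → rt; evaporate; then Mg(OMe)2, MeOH, 65 °C; cold aq NH4Cl
Reagents that add atoms: none
Why: Proposed new method: oxalyl chloride converts the carboxylate of 6 into acid chloride 8 without liberating acid, and 8 (directly or through its methoxycarbonyl ketene, formed with pyridine) C-acylates the chelated magnesium enolate of 7 to give 9, which makes the first ring A bond (C5–C6; the two malonate carbonyls are equivalent until ring B is closed). Mg(OMe)2 then deprotonates 9 twice, the terminal methylene carbon attacks the remaining methyl ester of the former malonate (C8–C8a) in a 6-exo-trig Dieckmann closure, methoxide is expelled, and the cyclohexane-1,3,5-trione enolises to the arene, the only irreversible event of the sequence. The closest known reaction types are the MgCl2/amine C-acylation of 3-oxoglutarates by acid chlorides, the Claisen cyclisation of 3,5-dioxo esters and of 4-hydroxy-2-pyranones to phloroglucinols, and the sodium-mediated trimerisation of malonates to phloroglucinol tricarboxylates; none has been shown for a malonyl unit bearing a branched secondary alkyl group. Activating one carboxyl as the chloride answers the two weaknesses of a plain diester: a stabilised enolate does not attack a hindered methyl ester, and 7 self-condenses under the forcing conditions that would then be needed. No stereocentre is formed; C3 and C4 are not alpha to any carbonyl, so base cannot epimerise them, and the acetal at C2 is inert to base. The selectivity required is C- over O-acylation, which the chelated magnesium enolate favours; a 2-pyranone arising from O-acylation would be reopened by methoxide and drained into the same arene. Any 8 left unreacted is returned to 5 by the methanol of the last stage.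

Step 5
Reactants: 10 dimethyl 5-[(4R,5R)-6,6-dimethoxy-2-methyl-5-(propan-2-yl)hexan-4-yl]-2,4,6-trihydroxybenzene-1,3-dicarboxylate; 11 1,3,5-trimethoxybenzene
Product: 13 dimethyl (2R,3R,4R)-5,7-dihydroxy-4-(2-methylpropyl)-3-(propan-2-yl)-2-(2,4,6-trimethoxyphenyl)chromane-6,8-dicarboxylate, via 2-methoxychromane 12 (not isolated)
Conditions: BF3·OEt2, CH2Cl2, −40 °C; then 11 (1.5 equiv), −40 → 0 °C; aq NaHCO3
Reagents that add atoms: none
Why: The Lewis acid ionises the dimethyl acetal and an ortho phenol closes to the mixed acetal 12 (either ortho hydroxyl gives the same compound); re-ionisation gives a cyclic oxocarbenium ion that undergoes Friedel–Crafts arylation by 11. The arene should add anti to the C3 isopropyl group to set C2 (R), and reversible C2–O1 ionisation of the electron-rich benzylic ether should let the all-trans isomer accumulate.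

Step 6
Reactants: 13 dimethyl (2R,3R,4R)-5,7-dihydroxy-4-(2-methylpropyl)-3-(propan-2-yl)-2-(2,4,6-trimethoxyphenyl)chromane-6,8-dicarboxylate
Product: 14 dimethyl (2R,3R,4R)-5,7-dimethoxy-4-(2-methylpropyl)-3-(propan-2-yl)-2-(2,4,6-trimethoxyphenyl)chromane-6,8-dicarboxylate
Conditions: MeI, K2CO3, DMF, 40 °C
Reagents that add atoms: iodomethane, CI
Why: Williamson O-methylation of the two remaining phenols (both hydrogen-bonded to esters, hence warm DMF and excess base), so that the hydride reduction does not pass through ortho-hydroxybenzyl alcohols, which would lose water to ortho-quinone methides.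

Step 7
Reactants: 14 dimethyl (2R,3R,4R)-5,7-dimethoxy-4-(2-methylpropyl)-3-(propan-2-yl)-2-(2,4,6-trimethoxyphenyl)chromane-6,8-dicarboxylate
Product: 15 [(2R,3R,4R)-5,7-dimethoxy-4-(2-methylpropyl)-3-(propan-2-yl)-2-(2,4,6-trimethoxyphenyl)chromane-6,8-diyl]dimethanol
Conditions: LiAlH4, THF, 0 → 40 °C; then H2O, aq NaOH
Reagents that add atoms: none
Why: LiAlH4 reduction of both aryl esters to benzylic alcohols; nothing else in 14 is reducible, and the basic work-up does not touch the benzylic C2–O1 ether.

Step 8
Reactants: 15 [(2R,3R,4R)-5,7-dimethoxy-4-(2-methylpropyl)-3-(propan-2-yl)-2-(2,4,6-trimethoxyphenyl)chromane-6,8-diyl]dimethanol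
Product: 16 (2R,3R,4R)-5,7-dimethoxy-4-(2-methylpropyl)-3-(propan-2-yl)-2-(2,4,6-trimethoxyphenyl)chromane-6,8-dicarbaldehyde
Conditions: MnO2 (excess), CH2Cl2, rt
Reagents that add atoms: none
Why: MnO2 oxidation of electron-rich benzylic alcohols stops at the aldehyde and is neutral, so C2–O1 is not ionised.

Step 9
Reactants: 16 (2R,3R,4R)-5,7-dimethoxy-4-(2-methylpropyl)-3-(propan-2-yl)-2-(2,4,6-trimethoxyphenyl)chromane-6,8-dicarbaldehyde
Product: 17 (2R,3R,4R)-2-(3,5-diformyl-2,4,6-trimethoxyphenyl)-5,7-dimethoxy-4-(2-methylpropyl)-3-(propan-2-yl)chromane-6,8-dicarbaldehyde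
Conditions: Cl2CHOMe, TiCl4 (excess), CH2Cl2, −20 → 0 °C; then ice-water
Reagents that add atoms: dichloromethyl methyl ether, COC(Cl)Cl; water, O
Why: Rieche formylation: the TiCl4-activated chloro(methoxy)methyl cation attacks the only free arene positions, C3' and C5' of ring C, each ortho or para to three methoxy groups. Ring A is fully substituted, and each formyl group introduced makes C2–O1 less prone to ionisation.

Step 10
Reactants: 17 (2R,3R,4R)-2-(3,5-diformyl-2,4,6-trimethoxyphenyl)-5,7-dimethoxy-4-(2-methylpropyl)-3-(propan-2-yl)chromane-6,8-dicarbaldehyde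
Product: 18 (2R,3R,4R)-2-(3,5-diformyl-2,4,6-trihydroxyphenyl)-5,7-dihydroxy-4-(2-methylpropyl)-3-(propan-2-yl)chromane-6,8-dicarbaldehyde (sideroxylonal C)
Conditions: BBr3 (excess), CH2Cl2, −78 °C → rt; then H2O
Reagents that add atoms: none
Why: BBr3 cleavage of aryl methyl ethers; every methoxy group is ortho to a formyl group, so boron chelation to the carbonyl assists each demethylation, and the fourfold formylated rings no longer support ionisation at C2.

## Compound list

1 | 3-methylbutanal | CC(C)CC=O | starting material
2 | dimethyl propanedioate | COC(=O)CC(=O)OC | starting material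
3 | dimethyl 2-(3-methylbutylidene)propanedioate | COC(=O)C(=CCC(C)C)C(=O)OC | intermediate
4 | dimethyl 2-[(3R,4R)-3-formyl-2,6-dimethylheptan-4-yl]propanedioate | O=C[C@H](C(C)C)[C@@H](CC(C)C)C(C(=O)OC)C(=O)OC | intermediate (not isolated)
5 | dimethyl 2-[(4R,5R)-6,6-dimethoxy-2-methyl-5-(propan-2-yl)hexan-4-yl]propanedioate | COC(OC)[C@H](C(C)C)[C@@H](CC(C)C)C(C(=O)OC)C(=O)OC | intermediate
6 | potassium 2-[(4R,5R)-6,6-dimethoxy-2-methyl-5-(propan-2-yl)hexan-4-yl]-3-methoxy-3-oxopropanoate | [K+].COC(OC)[C@H](C(C)C)[C@@H](CC(C)C)C(C(=O)OC)C([O-])=O | intermediate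
7 | dimethyl 3-oxopentanedioate | COC(=O)CC(=O)CC(=O)OC | starting material
8 | methyl 3-chloro-2-[(4R,5R)-6,6-dimethoxy-2-methyl-5-(propan-2-yl)hexan-4-yl]-3-oxopropanoate | COC(OC)[C@H](C(C)C)[C@@H](CC(C)C)C(C(=O)OC)C(Cl)=O | intermediate (not isolated)
9 | trimethyl 1-[(4R,5R)-6,6-dimethoxy-2-methyl-5-(propan-2-yl)hexan-4-yl]-2,4-dioxopentane-1,3,5-tricarboxylate | COC(OC)[C@H](C(C)C)[C@@H](CC(C)C)C(C(=O)OC)C(=O)C(C(=O)OC)C(=O)CC(=O)OC | intermediate (not isolated)
10 | dimethyl 5-[(4R,5R)-6,6-dimethoxy-2-methyl-5-(propan-2-yl)hexan-4-yl]-2,4,6-trihydroxybenzene-1,3-dicarboxylate | COC(OC)[C@H](C(C)C)[C@@H](CC(C)C)c1c(O)c(C(=O)OC)c(O)c(C(=O)OC)c1O | intermediate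
11 | 1,3,5-trimethoxybenzene | COc1cc(OC)cc(OC)c1 | starting material
12 | dimethyl (3R,4R)-5,7-dihydroxy-2-methoxy-4-(2-methylpropyl)-3-(propan-2-yl)chromane-6,8-dicarboxylate | CC(C)C[C@H]1c2c(O)c(C(=O)OC)c(O)c(C(=O)OC)c2OC(OC)[C@@H]1C(C)C | intermediate (not isolated)
13 | dimethyl (2R,3R,4R)-5,7-dihydroxy-4-(2-methylpropyl)-3-(propan-2-yl)-2-(2,4,6-trimethoxyphenyl)chromane-6,8-dicarboxylate | CC(C)C[C@H]1c2c(O)c(C(=O)OC)c(O)c(C(=O)OC)c2O[C@@H](c2c(OC)cc(OC)cc2OC)[C@@H]1C(C)C | intermediate
14 | dimethyl (2R,3R,4R)-5,7-dimethoxy-4-(2-methylpropyl)-3-(propan-2-yl)-2-(2,4,6-trimethoxyphenyl)chromane-6,8-dicarboxylate | CC(C)C[C@H]1c2c(OC)c(C(=O)OC)c(OC)c(C(=O)OC)c2O[C@@H](c2c(OC)cc(OC)cc2OC)[C@@H]1C(C)C | intermediate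
15 | [(2R,3R,4R)-5,7-dimethoxy-4-(2-methylpropyl)-3-(propan-2-yl)-2-(2,4,6-trimethoxyphenyl)chromane-6,8-diyl]dimethanol | CC(C)C[C@H]1c2c(OC)c(CO)c(OC)c(CO)c2O[C@@H](c2c(OC)cc(OC)cc2OC)[C@@H]1C(C)C | intermediate
16 | (2R,3R,4R)-5,7-dimethoxy-4-(2-methylpropyl)-3-(propan-2-yl)-2-(2,4,6-trimethoxyphenyl)chromane-6,8-dicarbaldehyde | CC(C)C[C@H]1c2c(OC)c(C=O)c(OC)c(C=O)c2O[C@@H](c2c(OC)cc(OC)cc2OC)[C@@H]1C(C)C | intermediate
17 | (2R,3R,4R)-2-(3,5-diformyl-2,4,6-trimethoxyphenyl)-5,7-dimethoxy-4-(2-methylpropyl)-3-(propan-2-yl)chromane-6,8-dicarbaldehyde | CC(C)C[C@H]1c2c(OC)c(C=O)c(OC)c(C=O)c2O[C@@H](c2c(OC)c(C=O)c(OC)c(C=O)c2OC)[C@@H]1C(C)C | intermediate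
18 | (2R,3R,4R)-2-(3,5-diformyl-2,4,6-trihydroxyphenyl)-5,7-dihydroxy-4-(2-methylpropyl)-3-(propan-2-yl)chromane-6,8-dicarbaldehyde (sideroxylonal C) | CC(C)C[C@H]1c2c(O)c(C=O)c(O)c(C=O)c2O[C@@H](c2c(O)c(C=O)c(O)c(C=O)c2O)[C@@H]1C(C)C | target

## Step count and least certain steps

Total: 10 steps. Longest linear sequence: 10 steps, from 1 to 18; 2, 7 and 11 enter as purchased compounds.

Step 4 (key step). The most likely failure is a stalled intermolecular C-acylation, because the acyl carbon of 8 is flanked by a branched secondary centre. Ketene dimerisation, O-acylation of the enolate, attack of the acid chloride on the neighbouring acetal, or self-condensation of 7 in the methoxide stage could then take over, and retro-Claisen cleavage of 9 by methoxide is a further drain. The fallback separates the two bond formations into known reaction types and isolates the intermediate. It sets out from 5. Exhaustive saponification (excess KOH, aqueous MeOH, 60 °C) would give dipotassium 2-[(4R,5R)-6,6-dimethoxy-2-methyl-5-(propan-2-yl)hexan-4-yl]propanedioate F1. Oxalyl chloride in CH2Cl2 at 0 °C would convert it into 2-[(4R,5R)-6,6-dimethoxy-2-methyl-5-(propan-2-yl)hexan-4-yl]propanedioyl dichloride F2. With the magnesium enolate of 7 (MgCl2, pyridine), F2 should undergo the established C-acylation and lactonisation of a malonyl dichloride with a beta-keto ester to give methyl 3-[(4R,5R)-6,6-dimethoxy-2-methyl-5-(propan-2-yl)hexan-4-yl]-4-hydroxy-6-(2-methoxy-2-oxoethyl)-2-oxo-2H-pyran-5-carboxylate F3, which is isolated. Mg(OMe)2 in refluxing MeOH would then effect the known Claisen recyclisation of a 4-hydroxy-2-pyranone, in which the side-chain carbanion attacks the lactone carbonyl, and the fallback returns to the route at 10.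

Step 2. The conjugate addition to a beta-alkyl alkylidene malonate may be slow. Amine-induced deconjugation of 3 and self-aldol reaction of 1 could then compete, and syn selectivity could erode or C3 could epimerise before the acetal is formed. The fallback replaces enamine activation of the donor by Lewis-acid activation of the acceptor and sets out from 3. S-ethyl 3-methylbutanethioate F4 (from 3-methylbutanoyl chloride and ethanethiol) would be converted with LDA and Me3SiCl into {[(1Z)-1-(ethylsulfanyl)-3-methylbut-1-en-1-yl]oxy}(trimethyl)silane F5. A Mukaiyama–Michael addition of F5 to 3, catalysed by the divalent copper complex [Cu(tBu-box)](SbF6)2 with (CF3)2CHOH at −78 °C, would follow, with the ligand enantiomer and the enolsilane geometry chosen for the required C4 and syn relationship. It should give dimethyl 2-{(3R,4S)-3-[(ethylsulfanyl)carbonyl]-2,6-dimethylheptan-4-yl}propanedioate F6; the changed C4 descriptor reflects only the priority of the thioester branch. Fukuyama reduction (Et3SiH, Pd/C) would return the sequence to 4, which is acetalised to 5 as in step 2.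

Step 5. Over-arylation is the main risk: the open-chain methyl oxocarbenium ion, or the product after renewed C2–O1 ionisation, can capture a second molecule of 11. Loss of the C3 proton from the oxocarbenium ion (elimination to a 4H-chromene) and incomplete facial selectivity at C2 are further risks. The fallback forms the C2–aryl bond by carbonyl addition and closes ring B afterwards, with no free arene present. It sets out from 10. Aqueous AcOH would give the lactol dimethyl (3R,4R)-2,5,7-trihydroxy-4-(2-methylpropyl)-3-(propan-2-yl)chromane-6,8-dicarboxylate F7. After deprotonation of the phenols with NaH, (2,4,6-trimethoxyphenyl)lithium F8 (from 11 and n-BuLi) would add to the ring-opened aldehyde to give dimethyl 2,4,6-trihydroxy-5-[(4R,5R)-6-hydroxy-2-methyl-5-(propan-2-yl)-6-(2,4,6-trimethoxyphenyl)hexan-4-yl]benzene-1,3-dicarboxylate F9 (carbinol epimers). Catalytic pyridinium tosylate in CH2Cl2 would then close the ring through the benzylic cation, and the fallback returns at 13.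

Step 9. The second formylation may stop short, because the first formyl group and the TiCl4-bound ring A aldehydes deactivate the substrate. The Lewis acid may also ionise C2–O1 while ring C is still electron-rich, leading to epimerisation at C2 or ring opening. The fallback reverses the order of deprotection and formylation and sets out from 16. BBr3 would first give (2R,3R,4R)-5,7-dihydroxy-4-(2-methylpropyl)-3-(propan-2-yl)-2-(2,4,6-trihydroxyphenyl)chromane-6,8-dicarbaldehyde F10. Vilsmeier–Haack diformylation of its free phloroglucinol ring (POCl3, DMF; then aq NaOAc), a reaction that needs no strong Lewis acid, would return directly at 18.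

## Further compounds

F1 | step 4 | dipotassium 2-[(4R,5R)-6,6-dimethoxy-2-methyl-5-(propan-2-yl)hexan-4-yl]propanedioate | [K+].[K+].COC(OC)[C@H](C(C)C)[C@@H](CC(C)C)C(C([O-])=O)C([O-])=O
F2 | step 4 | 2-[(4R,5R)-6,6-dimethoxy-2-methyl-5-(propan-2-yl)hexan-4-yl]propanedioyl dichloride | COC(OC)[C@H](C(C)C)[C@@H](CC(C)C)C(C(Cl)=O)C(Cl)=O
F3 | step 4 | methyl 3-[(4R,5R)-6,6-dimethoxy-2-methyl-5-(propan-2-yl)hexan-4-yl]-4-hydroxy-6-(2-methoxy-2-oxoethyl)-2-oxo-2H-pyran-5-carboxylate | COC(OC)[C@H](C(C)C)[C@@H](CC(C)C)C1=C(O)C(C(=O)OC)=C(CC(=O)OC)OC1=O
F4 | step 2 | S-ethyl 3-methylbutanethioate | CCSC(=O)CC(C)C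
F5 | step 2 | {[(1Z)-1-(ethylsulfanyl)-3-methylbut-1-en-1-yl]oxy}(trimethyl)silane | CCS/C(O[Si](C)(C)C)=C\C(C)C
F6 | step 2 | dimethyl 2-{(3R,4S)-3-[(ethylsulfanyl)carbonyl]-2,6-dimethylheptan-4-yl}propanedioate | CCSC(=O)[C@H](C(C)C)[C@@H](CC(C)C)C(C(=O)OC)C(=O)OC
F7 | step 5 | dimethyl (3R,4R)-2,5,7-trihydroxy-4-(2-methylpropyl)-3-(propan-2-yl)chromane-6,8-dicarboxylate | CC(C)C[C@H]1c2c(O)c(C(=O)OC)c(O)c(C(=O)OC)c2OC(O)[C@@H]1C(C)C
F8 | step 5 | (2,4,6-trimethoxyphenyl)lithium | [Li]c1c(OC)cc(OC)cc1OC
F9 | step 5 | dimethyl 2,4,6-trihydroxy-5-[(4R,5R)-6-hydroxy-2-methyl-5-(propan-2-yl)-6-(2,4,6-trimethoxyphenyl)hexan-4-yl]benzene-1,3-dicarboxylate | COc1cc(OC)c(C(O)[C@H](C(C)C)[C@@H](CC(C)C)c2c(O)c(C(=O)OC)c(O)c(C(=O)OC)c2O)c(OC)c1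
F10 | step 9 | (2R,3R,4R)-5,7-dihydroxy-4-(2-methylpropyl)-3-(propan-2-yl)-2-(2,4,6-trihydroxyphenyl)chromane-6,8-dicarbaldehyde | CC(C)C[C@H]1c2c(O)c(C=O)c(O)c(C=O)c2O[C@@H](c2c(O)cc(O)cc2O)[C@@H]1C(C)C
A1 | alternative 1 | (2E)-5-methyl-2-(propan-2-yl)hex-2-enal | CC(C)C/C=C(/C=O)C(C)C
A2 | alternative 1 | benzene-1,3,5-triol | Oc1cc(O)cc(O)c1
A3 | alternative 1 | (3R,4R)-4-(2-methylpropyl)-3-(propan-2-yl)chromane-2,5,7-triol | CC(C)C[C@H]1c2c(O)cc(O)cc2OC(O)[C@@H]1C(C)C
A4 | alternative 2 | 2,4-dibromo-6-[(4R)-2,6-dimethylhept-2-en-4-yl]-3,5-dimethoxyphenol | CC(C)C[C@H](C=C(C)C)c1c(OC)c(Br)c(OC)c(Br)c1O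
A5 | alternative 2 | 2-(dimethoxymethyl)-1,3,5-trimethoxybenzene | COC(OC)c1c(OC)cc(OC)cc1OC
A6 | alternative 2 | (2R,3S,4R)-6,8-dibromo-5,7-dimethoxy-4-(2-methylpropyl)-3-(prop-1-en-2-yl)-2-(2,4,6-trimethoxyphenyl)chromane | CC(C)C[C@H]1c2c(OC)c(Br)c(OC)c(Br)c2O[C@@H](c2c(OC)cc(OC)cc2OC)[C@@H]1C(C)=C
A7 | alternative 3 | 3,5-dimethoxy-2-(trimethylsilyl)phenyl trifluoromethanesulfonate | COc1cc(OC)c([Si](C)(C)C)c(OS(=O)(=O)C(F)(F)F)c1
A8 | alternative 3 | ethyl (2E,4R,5R)-5-hydroxy-4-(propan-2-yl)-5-(2,4,6-trimethoxyphenyl)pent-2-enoate | CCOC(=O)/C=C/[C@@H](C(C)C)[C@@H](O)c1c(OC)cc(OC)cc1OC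
A9 | alternative 3 | ethyl 2-[(2R,3R,4R)-5,7-dimethoxy-3-(propan-2-yl)-2-(2,4,6-trimethoxyphenyl)chroman-4-yl]acetate | CCOC(=O)C[C@H]1c2c(OC)cc(OC)cc2O[C@@H](c2c(OC)cc(OC)cc2OC)[C@@H]1C(C)C
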